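All runs are simulated from invented constants, noise included.

The next flask was to hold 0.74 M free monomer against 26 mM initiator, the same charge as Thursday's and Tuesday's runs, with 0.370 M protic impurity. I had to decide whether that impurity could stay or had to come down first.

| flask | free monomer | protic impurity | initiator | remark | time |
|---|---|---|---|---|---|
| Thursday's | 0.74 M | 0.18 M | 26 mM | run made earlier |  |
| Tuesday's | 0.74 M | 0.74 M | 26 mM | run made earlier |  |
| flask | 0.74 M | 0.370 M | 26 mM |  | 40 h |

- Thursday's (time / h: monomer in chains / %, free monomer / %): 3.00: 10.1, 86.7; 6.00: 16.6, 77.4; 12.0: 27.1, 63.8; 20.0: 35.5, 52.3; 40.0: 41.0, 41.7
- Tuesday's (time / h: monomer in chains / %, free monomer / %): 4.00: 11.1, 73.6; 10.0: 20.0, 52.7; 20.0: 21.7, 37.7; 30.0: 20.3, 30.9; 40.0: 16.6, 28.3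

(standard deviation of a reading: 0.5 percentage points)

* whether the average number of monomer units in a chain (chains begun, living or dead) reaches 3.0 by 40 h (yes / no)
* average number of monomer units in a chain (chains begun, living or dead) at 40 h

- the average divides the monomer in chains by the number of chains begun, living and dead together
- what may be going on: free monomer + initiator -> living end + monomer in chains; free monomer + living end -> monomer in chains + living end; monomer in chains + living end -> free monomer + living end; protic impurity + free monomer -> quenched substrate; living end + monomer in chains -> dead end
- the earlier runs do not show the number of chains; that part of a forecast is a guess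

One initiator begins one chain, and a chain that dies still counts, so I froze the number of chains begun at the initiator charge; that count was a guess, since the earlier runs do not show it. The average length (number-average degree of polymerisation) then follows from one ratio, L = 28.5, the full length: the units per chain if the whole charge of free monomer stood in chains.

length = L × share of the charge in chains

share needed = 3.0 / L = 10.5%

Tuesday's run had more protic impurity than the flask, yet it still held 16.6% in chains at 40.0 h, more than the share needed. Thursday's run held 41.0%. I placed the flask between them by its impurity, a straight line and so a rough one:

share at 40 h = 32.7%

length = L × share = 9.31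

So I left the impurity at 0.370 M and charged the flask as planned.

The forecast answered yes and gave a length of 8.8, below my figure; of the initiator it said: “No induction appears, so initiation is probably nearly complete”. The flask gave yes and 9.09.

    free monomer + initiator → living end + monomer in chains (k = 1.90 M⁻¹ h⁻¹)
    free monomer + living end → monomer in chains + living end, rate k2*[living end]*[free monomer] (k = 2.10 M⁻¹ h⁻¹)
    monomer in chains + living end → free monomer + living end, rate k3*[living end] as long as [monomer in chains] is above zero (k = 0.590 h⁻¹)
    protic impurity + free monomer → quenched substrate (k = 0.0600 M⁻¹ h⁻¹)
    living end + monomer in chains → dead end (k = 0.0500 M⁻¹ h⁻¹)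

In the flask, free monomer entered chains while the initiator fell to 0.662% of its charge by 4.00 h, and the wanted length was passed at 3.19 h, with 16.4% of the free monomer reacted. Protic impurity kept taking free monomer, giving 30.6% quenched substrate by 40.0 h, when monomer in chains was made at 0.940 of the rate it was used up, each step taken net, and stood at 31.9% of the charge, which L turns into 9.09. Living ends then stood at 17.7 mM, and with dead ends the chains begun came to 26.0 mM. At 400 h the flask held 11.0% in chains, a length by L of 3.12.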